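## Retrosynthetic overview

1. The target is 5,3',5'-trihydroxy-6,7,2'-trimethoxyflavone, which is achiral. The phenols are freed last: the C5 methyl ether peri to the C4 carbonyl is cleaved under chelation control, then the two ring B benzyl ethers are removed by hydrogenolysis.
2. Ring C is the only ring made. It is opened at O1–C2 to an ortho-hydroxyaryl ynone that already holds every carbon of the flavone.
3. The strategy rests on ring A. O1 (on C8a) and the C4 carbonyl carbon (on C4a) sit on neighbouring carbons directly beside the unbroken C5/C6/C7 methoxy row. This pattern arises when a carboxylate oxygen adds to 3,4,5-trimethoxybenzyne and its acyl group moves to the adjacent carbon, so O1–C8a and C4–C4a are cut together to give a silylaryl triflate and an arylpropiolic acid.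
4. The silyl triflate comes from 3,4,5-trimethoxyphenol by bromination, O-silylation and retro-Brook/triflation. The acid comes from 3,5-dibromosalicylaldehyde by O-methylation, double borylation–oxidation, benzylation, Ohira–Bestmann alkynylation and carboxylation.
5. Ring order: rings A and B are bought, and ring C is closed in step 10, after the key step.

Key step: step 9

Remark on the chemistry: the target has no stereocentre. The enaminone passed through in the ring closure is drawn without alkene geometry, because both isomers lead to the same flavone.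

## Route

Step 1
Reactants: 1 3,4,5-trimethoxyphenol
Product: 2 2-bromo-3,4,5-trimethoxyphenol
Conditions: NBS (1.0 equiv), CH2Cl2, −78 °C to 0 °C
Reagents that add atoms: N-bromosuccinimide, O=C1CCC(=O)N1Br
Why: Electrophilic aromatic bromination should give a single monobromide, because the para position of the phenol is blocked by a methoxy group and the two free ortho positions are equivalent.

Step 2
Reactants: 2 2-bromo-3,4,5-trimethoxyphenol
Product: 3 (2-bromo-3,4,5-trimethoxyphenoxy)trimethylsilane
Conditions: HMDS (0.7 equiv), THF, 70 °C; volatiles removed in vacuo, used crude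
Reagents that add atoms: hexamethyldisilazane, C[Si](C)(C)N[Si](C)(C)C
Why: O-silylation of a phenol with HMDS needs no added base, has a volatile co-product and leaves the aryl bromide and the methyl ethers untouched.

Step 3
Reactants: 3 (2-bromo-3,4,5-trimethoxyphenoxy)trimethylsilane
Product: 6 3,4,5-trimethoxy-2-(trimethylsilyl)phenyl trifluoromethanesulfonate, via aryllithium 4 (not isolated), via lithium 2-silylphenoxide 5 (not isolated)
Conditions: n-BuLi (1.1 equiv), THF, −78 °C, 30 min; then Tf2O (1.2 equiv), −78 °C to 0 °C
Reagents that add atoms: trifluoromethanesulfonic anhydride, O=S(=O)(C(F)(F)F)OS(=O)(=O)C(F)(F)F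
Why: Bromine–lithium exchange is fast at −78 °C, the aryllithium takes the silyl group from the neighbouring oxygen (retro-Brook 1,3 O-to-C silyl migration), and the released phenoxide is O-sulfonylated in the same flask.

Step 4
Reactants: 7 3,5-dibromo-2-hydroxybenzaldehyde
Product: 8 3,5-dibromo-2-methoxybenzaldehyde
Conditions: MeI (1.5 equiv), K2CO3, DMF, rt
Reagents that add atoms: iodomethane, CI
Why: Williamson etherification of an acidic phenol should proceed cleanly because the aldehyde cannot enolise and the aryl bromides are inert to carbonate.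

Step 5
Reactants: 8 3,5-dibromo-2-methoxybenzaldehyde
Product: 10 3,5-dihydroxy-2-methoxybenzaldehyde, via bis(pinacol boronate) 9 (not isolated)
Conditions: B2pin2 (2.4 equiv), Pd(dppf)Cl2 (5 mol%), KOAc (6 equiv), 1,4-dioxane, 90 °C; cool to 0 °C, dilute with THF, 30% aq H2O2 (excess), 0 °C to rt (residual KOAc as buffer); Na2S2O3 quench
Reagents that add atoms: hydrogen peroxide, OO
Why: Miyaura borylation tolerates the aldehyde and replaces both C–Br bonds, and the boronate oxidation (1,2-aryl shift from boron to peroxide oxygen) is much faster than a Dakin reaction at an aldehyde lacking a free ortho or para hydroxy group.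

Step 6
Reactants: 10 3,5-dihydroxy-2-methoxybenzaldehyde
Product: 11 3,5-bis(benzyloxy)-2-methoxybenzaldehyde
Conditions: BnBr (2.3 equiv), K2CO3, DMF, 50 °C, under N2
Reagents that add atoms: benzyl bromide, BrCc1ccccc1
Why: Double Williamson etherification masks both phenols as ethers that withstand butyllithium at low temperature, fluoride and amines, and that leave at the end under neutral hydrogenolysis.

Step 7
Reactants: 11 3,5-bis(benzyloxy)-2-methoxybenzaldehyde; 12 dimethyl (1-diazo-2-oxopropyl)phosphonate
Product: 13 1,5-bis(benzyloxy)-3-ethynyl-2-methoxybenzene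
Conditions: 12 (1.3 equiv), K2CO3 (2 equiv), MeOH–THF, rt
Reagents that add atoms: none
Why: In the Ohira–Bestmann homologation, methanolysis of 12 releases the diazomethylphosphonate anion, which adds to the non-enolisable aldehyde and, after loss of phosphate and nitrogen and a 1,2-hydrogen shift, gives the terminal alkyne without harming the ethers.

Step 8
Reactants: 13 1,5-bis(benzyloxy)-3-ethynyl-2-methoxybenzene
Product: 15 3-[3,5-bis(benzyloxy)-2-methoxyphenyl]prop-2-ynoic acid, via lithium acetylide 14 (not isolated)
Conditions: n-BuLi (1.05 equiv), THF, −78 °C; dried CO2 gas, −78 °C to rt; 1 M HCl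
Reagents that add atoms: carbon dioxide, O=C=O
Why: The alkyne C–H is by far the most acidic site, so one equivalent of base at −78 °C gives only the acetylide (no benzylic or ring lithiation), and its carboxylation with CO2 is a standard route to arylpropiolic acids.

Step 9
Reactants: 15 3-[3,5-bis(benzyloxy)-2-methoxyphenyl]prop-2-ynoic acid; 6 3,4,5-trimethoxy-2-(trimethylsilyl)phenyl trifluoromethanesulfonate
Product: 19 3-[3,5-bis(benzyloxy)-2-methoxyphenyl]-1-(2-hydroxy-4,5,6-trimethoxyphenyl)prop-2-yn-1-one, via cesium arylpropiolate 16 (not isolated), via 3,4,5-trimethoxybenzyne 17 (not isolated), via cesium phenoxide 18 (not isolated)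
Conditions: 15 (1.5 equiv), Cs2CO3 (0.5 equiv per acid), MeOH, rt; evaporate, azeotrope with toluene and dry in vacuo in the same flask; then CsF (3 equiv), 18-crown-6 (1 equiv), dry THF, 60 °C, 6 (1.0 equiv) added over 3 h; quench into cold 1 M HCl
Reagents that add atoms: none
Why: Fluoride strips the silyl group from 6 and triflate leaves, so aryne 17 is released slowly into an excess of dry carboxylate 16, whose oxygen adds to the aryne carbon flanked by C–H (the future C8a) and leaves the aryl anion on the carbon next to the methoxy group (the future C4a). This anion attacks the ester carbonyl two bonds away, the strained benzoxetene alkoxide reopens by C–O cleavage, and phenoxide 18 results, so that O1–C8a and C4–C4a are both made and the acyl group has formally moved from oxygen to the ortho carbon. The closest known reaction type is the fluoride-induced insertion of arynes into the C–O bond of carboxylic acids (arylpropiolic acids included), and the acyl shift itself is that of an anionic ortho-Fries rearrangement. No ring is closed and no stereocentre is formed, because in dry THF there is no proton to complete an oxa-Michael addition of 18 to its own triple bond, so the open-chain phenoxide should persist until the cold acid quench. The regioselectivity needed (oxygen at C8a, not at C4a) is secured by the methoxy group next to the triple bond of 17, which distorts the aryne and inductively stabilises the adjacent carbanion, as is general for 3-alkoxyarynes. The chemoselectivity needed is acyl shift over protonation, secured by the acid-free medium, and carboxylate over phenoxide as the aryne trap, favoured by the excess of 16 and the slow addition of 6, with unused 15 recovered by bicarbonate extraction.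

Step 10
Reactants: 19 3-[3,5-bis(benzyloxy)-2-methoxyphenyl]-1-(2-hydroxy-4,5,6-trimethoxyphenyl)prop-2-yn-1-one
Product: 21 2-[3,5-bis(benzyloxy)-2-methoxyphenyl]-5,6,7-trimethoxy-4H-chromen-4-one, via beta-diethylamino enone 20 (not isolated)
Conditions: Et2NH (5 equiv), EtOH, 78 °C
Reagents that add atoms: none
Why: Aza-Michael addition of the secondary amine turns the ynone into an enaminone whose beta carbon is the only electrophilic site left, so the phenol closes ring C there by addition–elimination (overall 6-endo, O1–C2) and the 5-exo aurone pathway is shut out.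

Step 11
Reactants: 21 2-[3,5-bis(benzyloxy)-2-methoxyphenyl]-5,6,7-trimethoxy-4H-chromen-4-one
Product: 22 2-[3,5-bis(benzyloxy)-2-methoxyphenyl]-5-hydroxy-6,7-dimethoxy-4H-chromen-4-one
Conditions: MgI2·OEt2 (1.5 equiv), toluene–Et2O, 70 °C; 1 M HCl
Reagents that add atoms: none
Why: In this chelation-directed ether cleavage the mild Lewis acid activates only the ether it can bind together with the pyrone carbonyl (six-membered chelate at C4=O/C5–OMe), iodide removes that methyl group by SN2, and the C6, C7 and C2' methyl ethers and the benzyl ethers should stay.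

Step 12
Reactants: 22 2-[3,5-bis(benzyloxy)-2-methoxyphenyl]-5-hydroxy-6,7-dimethoxy-4H-chromen-4-one
Product: 23 2-(3,5-dihydroxy-2-methoxyphenyl)-5-hydroxy-6,7-dimethoxy-4H-chromen-4-one (target)
Conditions: H2 (1 atm), Pd/C (10 wt% Pd on carbon), THF–MeOH, rt, stopped at full debenzylation
Reagents that add atoms: none
Why: Catalytic hydrogenolysis cleaves the two benzylic C–O bonds under neutral conditions at one atmosphere, where the conjugated C2=C3 bond of a flavone and the methyl ethers are normally retained.

## Compound list

1 | 3,4,5-trimethoxyphenol | COc1cc(O)cc(OC)c1OC | starting material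
2 | 2-bromo-3,4,5-trimethoxyphenol | Oc1cc(OC)c(OC)c(OC)c1Br | intermediate
3 | (2-bromo-3,4,5-trimethoxyphenoxy)trimethylsilane | C[Si](C)(C)Oc1cc(OC)c(OC)c(OC)c1Br | intermediate
4 | [2,3,4-trimethoxy-6-(trimethylsilyloxy)phenyl]lithium (not isolated) | [Li]c1c(O[Si](C)(C)C)cc(OC)c(OC)c1OC | intermediate
5 | lithium 3,4,5-trimethoxy-2-(trimethylsilyl)phenoxide (not isolated) | [Li+].[O-]c1cc(OC)c(OC)c(OC)c1[Si](C)(C)C | intermediate
6 | 3,4,5-trimethoxy-2-(trimethylsilyl)phenyl trifluoromethanesulfonate | COc1cc(OS(=O)(=O)C(F)(F)F)c([Si](C)(C)C)c(OC)c1OC | intermediate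
7 | 3,5-dibromo-2-hydroxybenzaldehyde | O=Cc1cc(Br)cc(Br)c1O | starting material
8 | 3,5-dibromo-2-methoxybenzaldehyde | COc1c(Br)cc(Br)cc1C=O | intermediate
9 | 2-methoxy-3,5-bis(4,4,5,5-tetramethyl-1,3,2-dioxaborolan-2-yl)benzaldehyde (not isolated) | COc1c(C=O)cc(B2OC(C)(C)C(C)(C)O2)cc1B1OC(C)(C)C(C)(C)O1 | intermediate
10 | 3,5-dihydroxy-2-methoxybenzaldehyde | COc1c(O)cc(O)cc1C=O | intermediate
11 | 3,5-bis(benzyloxy)-2-methoxybenzaldehyde | COc1c(C=O)cc(OCc2ccccc2)cc1OCc1ccccc1 | intermediate
12 | dimethyl (1-diazo-2-oxopropyl)phosphonate | CC(=O)C(=[N+]=[N-])P(=O)(OC)OC | starting material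
13 | 1,5-bis(benzyloxy)-3-ethynyl-2-methoxybenzene | C#Cc1cc(OCc2ccccc2)cc(OCc2ccccc2)c1OC | intermediate
14 | lithium acetylide of 13 (not isolated) | [Li]C#Cc1cc(OCc2ccccc2)cc(OCc2ccccc2)c1OC | intermediate
15 | 3-[3,5-bis(benzyloxy)-2-methoxyphenyl]prop-2-ynoic acid | OC(=O)C#Cc1cc(OCc2ccccc2)cc(OCc2ccccc2)c1OC | intermediate
16 | cesium 3-[3,5-bis(benzyloxy)-2-methoxyphenyl]prop-2-ynoate (not isolated) | [Cs+].[O-]C(=O)C#Cc1cc(OCc2ccccc2)cc(OCc2ccccc2)c1OC | intermediate
17 | 3,4,5-trimethoxybenzyne (not isolated) | C1#CC(OC)=C(OC)C(OC)=C1 | intermediate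
18 | cesium phenoxide of 19 (not isolated) | [Cs+].[O-]c1cc(OC)c(OC)c(OC)c1C(=O)C#Cc1cc(OCc2ccccc2)cc(OCc2ccccc2)c1OC | intermediate
19 | 3-[3,5-bis(benzyloxy)-2-methoxyphenyl]-1-(2-hydroxy-4,5,6-trimethoxyphenyl)prop-2-yn-1-one | COc1cc(O)c(C(=O)C#Cc2cc(OCc3ccccc3)cc(OCc3ccccc3)c2OC)c(OC)c1OC | intermediate
20 | 3-[3,5-bis(benzyloxy)-2-methoxyphenyl]-3-(diethylamino)-1-(2-hydroxy-4,5,6-trimethoxyphenyl)prop-2-en-1-one, alkene geometry not fixed (not isolated) | CCN(CC)C(=CC(=O)c1c(O)cc(OC)c(OC)c1OC)c1cc(OCc2ccccc2)cc(OCc2ccccc2)c1OC | intermediate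
21 | 2-[3,5-bis(benzyloxy)-2-methoxyphenyl]-5,6,7-trimethoxy-4H-chromen-4-one | COc1cc2oc(-c3cc(OCc4ccccc4)cc(OCc4ccccc4)c3OC)cc(=O)c2c(OC)c1OC | intermediate
22 | 2-[3,5-bis(benzyloxy)-2-methoxyphenyl]-5-hydroxy-6,7-dimethoxy-4H-chromen-4-one | COc1cc2oc(-c3cc(OCc4ccccc4)cc(OCc4ccccc4)c3OC)cc(=O)c2c(O)c1OC | intermediate
23 | 2-(3,5-dihydroxy-2-methoxyphenyl)-5-hydroxy-6,7-dimethoxy-4H-chromen-4-one | COc1cc2oc(-c3cc(O)cc(O)c3OC)cc(=O)c2c(O)c1OC | target

## Step count and risks

Total step count: 12. Longest linear sequence: 9 (steps 4 to 12).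

**Step 9 (aryne insertion).**
- What may go wrong: the aryl anion may be protonated by adventitious water before the acyl shift (plain O-arylation). The product phenoxide may capture a second aryne. The propiolate may lose CO2 on heating. The triple bond may be attacked prematurely in the 5-exo sense once protons are present.
- Fallback: it sets out from 1 and 11 and comes back at 21, using classical flavone chemistry.
- C-acetylation of 1 with AcOH and BF3·OEt2 at 85 °C (Friedel–Crafts/Fries type, ortho to the phenol) should give 1-(2-hydroxy-4,5,6-trimethoxyphenyl)ethanone F1.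
- Claisen–Schmidt condensation of this ketone with aldehyde 11 (KOH, EtOH, rt) should give (E)-3-[3,5-bis(benzyloxy)-2-methoxyphenyl]-1-(2-hydroxy-4,5,6-trimethoxyphenyl)prop-2-en-1-one F2.
- Oxidative cyclisation with catalytic I2 in DMSO at 120 °C should close ring C and give 21.

**Step 11 (C5 demethylation).**
- What may go wrong: the cleavage may be sluggish with the mild magnesium Lewis acid. It may run on to the C6 ether once the C5 magnesium phenoxide is formed. Benzyl groups may be partly lost.
- Fallback: it sets out from 21 and comes back at 23. It changes the order of deprotection and the ring B protecting groups, so that a stronger Lewis acid can be used.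
- Hydrogenolysis of 21 (H2, Pd/C) should give 2-(3,5-dihydroxy-2-methoxyphenyl)-5,6,7-trimethoxy-4H-chromen-4-one F3.
- Acetylation (Ac2O, pyridine) should give its diacetate, 2-methoxy-5-(5,6,7-trimethoxy-4-oxo-4H-chromen-2-yl)-1,3-phenylene diacetate F4. Its ring B oxygens are poor Lewis bases and cannot release benzyl cations.
- BCl3 (1.2 equiv, CH2Cl2, −78 °C to 0 °C) should then remove only the chelated C5 methyl group to give 5-(5-hydroxy-6,7-dimethoxy-4-oxo-4H-chromen-2-yl)-2-methoxy-1,3-phenylene diacetate F5.
- Methanolysis (K2CO3, MeOH, rt) should give 23.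

**Step 5 (double borylation–oxidation).**
- What may go wrong: the second borylation at the position flanked by the methoxy group may stay incomplete. Protodeborylation may occur. Peroxide may attack the formyl group.
- Fallback: it sets out from 8 and comes back at 11. It replaces the boron chemistry and the separate benzylation by a direct C–O cross-coupling.
- Acetalisation of 8 (ethylene glycol, p-TsOH, toluene, water removal) should give 2-(3,5-dibromo-2-methoxyphenyl)-1,3-dioxolane F6.
- Ullmann-type etherification with benzyl alcohol (CuI, 3,4,7,8-tetramethyl-1,10-phenanthroline, Cs2CO3, toluene, 110 °C) should give 2-[3,5-bis(benzyloxy)-2-methoxyphenyl]-1,3-dioxolane F7.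
- Mild hydrolysis (1 M HCl, THF, rt) should give 11.

## Further compounds

F1 | step 9 | 1-(2-hydroxy-4,5,6-trimethoxyphenyl)ethanone | CC(=O)c1c(O)cc(OC)c(OC)c1OC
F2 | step 9 | (E)-3-[3,5-bis(benzyloxy)-2-methoxyphenyl]-1-(2-hydroxy-4,5,6-trimethoxyphenyl)prop-2-en-1-one | COc1cc(O)c(C(=O)/C=C/c2cc(OCc3ccccc3)cc(OCc3ccccc3)c2OC)c(OC)c1OC
F3 | step 11 | 2-(3,5-dihydroxy-2-methoxyphenyl)-5,6,7-trimethoxy-4H-chromen-4-one | COc1cc2oc(-c3cc(O)cc(O)c3OC)cc(=O)c2c(OC)c1OC
F4 | step 11 | 2-methoxy-5-(5,6,7-trimethoxy-4-oxo-4H-chromen-2-yl)-1,3-phenylene diacetate | COc1cc2oc(-c3cc(OC(C)=O)cc(OC(C)=O)c3OC)cc(=O)c2c(OC)c1OC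
F5 | step 11 | 5-(5-hydroxy-6,7-dimethoxy-4-oxo-4H-chromen-2-yl)-2-methoxy-1,3-phenylene diacetate | COc1cc2oc(-c3cc(OC(C)=O)cc(OC(C)=O)c3OC)cc(=O)c2c(O)c1OC
F6 | step 5 | 2-(3,5-dibromo-2-methoxyphenyl)-1,3-dioxolane | COc1c(Br)cc(Br)cc1C1OCCO1
F7 | step 5 | 2-[3,5-bis(benzyloxy)-2-methoxyphenyl]-1,3-dioxolane | COc1c(C2OCCO2)cc(OCc2ccccc2)cc1OCc1ccccc1
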